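(The data come from a simulation for an exercise; scatter was added.)

A closed, stirred vessel at constant temperature receives a charge of starting material, and the question is how much intermediate D stands in it along the way.

| flask | starting material | remark | time |
|---|---|---|---|
| south-east | 1.4 M | run made earlier |  |
| north-west | 2.2 M | run made earlier |  |
| flask | 1.0 M |  | 3.0 d |

- south-east (time / d: intermediate D / %, target / %, starting material / %): 0.250: 5.9, 3.0, 0; 0.500: 16.1, 2.2, 0.2; 0.833: 20.5, 1.3, 0; 1.25: 22.2, 2.9, 0; 2.00: 17.3, 1.0, 0; 4.00: 4.4, 2.1, 2.1
- north-west (time / d: intermediate D / %, target / %, starting material / %): 0.250: 8.8, 1.0, 0; 0.500: 14.8, 1.4, 0; 0.833: 21.0, 1.6, 0; 1.25: 22.8, 2.9, 0.7; 2.00: 17.9, 2.0, 1.3; 4.00: 4.9, 1.4, 0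

(scatter of a reading: 1 percentage point)

1. when, up to 3.0 d, the flask holds most intermediate D
2. the amount of intermediate D, in percent of the starting material charged, at that time
3. the first time at which intermediate D reaches 11%, in the same percent

At 1.25 d the south-east and north-west runs read 22.2% and 22.8% of intermediate D despite their different charges, with a scatter of 1 percentage point. So the rate, as a fraction of the charge per day, is read from the mean of both runs and assumed to hold for the flask. Over the first 0.250 d intermediate D gains 0.294 d⁻¹. Between 0.833 d and 1.25 d the gain is 0.0420 d⁻¹, slower by a factor of 7.00. By 2.00 d the sign has turned, with a loss of 0.0653 d⁻¹.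

The mean readings at 2.00 d and 4.00 d give the quantity to carry: the tail half-life, the time in which intermediate D halves once its fall has set in, 1.04 d. Run on to 3.0 d, this tail leaves 9.05%, less than the highest mean reading of 22.5%. By this reckoning the flask peaks inside the time allowed, near the reading at 1.25 d.

The forecast, holding that “the percent profile doesn't depend on concentration”, gives 22.7% at 1.12 d, with the level of 11% first reached at 0.34 d.

The flask gives 21.1% at 1.15 d and reaches 11% at 0.369 d, so each of the forecast's values is right within the tolerance.

    starting material → intermediate B (k = 8.70 × 10⁻⁵ s⁻¹)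
    intermediate B → side product (k = 4.80 × 10⁻⁴ s⁻¹)
    intermediate C → side product (k = 1.80 × 10⁻⁵ s⁻¹)
    starting material → intermediate A (k = 8.60 × 10⁻⁴ s⁻¹)
    intermediate C ⇌ intermediate D (K = 1.10, k = 5.00 × 10⁻⁵ s⁻¹)
    intermediate B → target (k = 1.00 × 10⁻⁴ s⁻¹)
    intermediate A ⇌ intermediate C (K = 9.00, k = 1.60 × 10⁻⁵ s⁻¹)

At that best time the flask holds intermediate C at 19.2%, and intermediate C and intermediate D interchange with a relaxation half-life of 0.0840 d by that step alone, short against 3.0 d. The flask holds 10.6% of intermediate D at 3.00 d. Carried 9.00 d further at the tail half-life of 1.04 d, that amount becomes 0.0263%, while the neighbouring flask, read at 12 d, holds 0.0436%.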